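Each flask starts with 0.020 M of each substrate against 100 µM of free catalyst, 200 to one, and its partner must first dissolve from the solid reagent.

common to all: left-handed substrate 0.020 M; solid reagent 0.0120 M; free catalyst 100 µM; right-handed substrate 0.020 M; time 30 min

|  | temperature | remark |
|---|---|---|
| red | 130 °C |  |
| violet |  | at 110 °C until 15 min, from then on at 130 °C |
| green | 110 °C |  |

    free catalyst + left-handed substrate ⇌ catalyst intermediate A (K1 = 42.3 M⁻¹, k1 = 98900 M⁻¹ min⁻¹, Ea1 = 51.0 kJ mol⁻¹, ΔH1 = 40.0 kJ mol⁻¹)
    free catalyst + right-handed substrate ⇌ catalyst intermediate B (K2 = 73 M⁻¹, k2 = 46100 M⁻¹ min⁻¹, Ea2 = 38.0 kJ mol⁻¹, ΔH2 = −39.0 kJ mol⁻¹)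
    partner + catalyst intermediate A → free catalyst + left-handed product (k3 = 1810 M⁻¹ min⁻¹, Ea3 = 41.0 kJ mol⁻¹)
    partner + catalyst intermediate B → free catalyst + right-handed product (k4 = 768 M⁻¹ min⁻¹, Ea4 = 56.0 kJ mol⁻¹)
    free catalyst + free catalyst ⇌ resting dimer (K5 = 5100 M⁻¹, k5 = 795 M⁻¹ min⁻¹, Ea5 = 41.0 kJ mol⁻¹, ΔH5 = −17.0 kJ mol⁻¹)
    solid reagent ⇌ partner, rate k6*(cs6 - [partner]) while solid is left; crystals form when [partner] > cs6 (cs6 = 0.64 mM, k6 = 0.0438 min⁻¹)
    (constants at 110 °C)

- free catalyst is single-handed; left-handed substrate and right-handed substrate are mirror images of each other, charged as a racemate, each of them at the stated concentration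
- two of one species on the left: rate k times its square, two consumed each time
- given per volume of solution although it is solid: solid reagent
- constants are those at 110 °C; use the activation energies and enthalpies for any other temperature
- at the start none of the solid reagent is in solution
- an excess is the difference of the two amounts in percent of their sum
- an excess is below zero if the other one leads

* the flask that comes out highest in excess of left-handed product over right-handed product, or "all alike" when all lie within 1.5 percentage points (red / violet / green / all alike)
* excess of left-handed product over right-handed product at the end, red
* excess of left-handed product over right-handed product at the end, violet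
* excess of left-handed product over right-handed product at the end, green

We reckon by hand, freezing what barely moves.

1. Substrates. Each product uses one partner, and the solid reagent dissolves at 0.0280 mM min⁻¹ at most, so 30 min allows 0.841 mM of product, far less than either substrate's charge. We freeze both substrates at their charge.

2. Catalyst. Free catalyst binds right-handed substrate, the slower binding, at 922 min⁻¹, while catalyst intermediate A meets partner at no more than 1.16 min⁻¹ at 110 °C. Because binding is much faster, we take both intermediates to stand in binding equilibrium, a pre-equilibrium.

3. Selectivity. Partner and free catalyst are common to both routes, so they cancel. What remains is the selectivity factor, the left-handed binding constant times its partner-step constant, over the same product for the right-handed route: 1.37 at 110 °C. The excess is that factor less one, over the factor plus one, which gives green 15.5%.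

4. Heat. The factor moves with one energy, the enthalpy of step 1 minus that of step 2, plus the activation energy of step 3 minus that of step 4: 64.0 kJ mol⁻¹. At 130 °C the factor becomes 3.70, and red reaches 57.4%.

5. Violet, first pass. Equal product from its cold and hot stretches would give 36.5%. Those equal weights are the weak link.

6. Violet, reforged. We leave out the resting dimer, which draws on both routes alike. Sharing the catalyst by the binding constants, partner is used up with a pseudo-first-order rate constant of 0.0802 min⁻¹ cold and 0.204 min⁻¹ hot. Where dissolving balances that use, product forms at 0.0181 mM min⁻¹ cold and 0.0231 mM min⁻¹ hot. The cold stretch starts without partner, which costs it about 8.06 min. That leaves 0.126 mM of product cold and 0.346 mM hot, and the weighted excess is 46.2%. We commit to red as highest.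

The forecast gives red 57.1%, violet 46.4% and green 15.4%, and names red as highest, with violet, in its words, “leaning towards the hot phase because the partner-limited turnover is faster then”. Its red lies 0.35 percentage points below ours.

The simulation gives red 57.1%, violet 46.3% and green 15.4%, with red highest.

A neighbouring flask, like red but kept at 105 °C, takes the same reckoning. The selectivity factor falls to 1.05, which gives an excess of 2.30%. In that flask, at 30.0 min, left-handed product stood at 0.421% and right-handed product at 0.401% of the substrates charged, and the simulated excess was 2.36%.

(The constants used here were drawn at random within sensible limits; the run is a simulation.)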